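**Assumption:** the target has no stereocentre and no stereogenic double bond (the prenyl alkene carries two identical methyls), so it is achiral and no asymmetric step is needed.

**Retrosynthetic overview**
- Target = 2-methoxy-5-prenyl-3,6-di(indol-3-yl)-1,4-benzoquinone: OMe and prenyl are para, and the two indol-3-yl groups are para.
- Last disconnection: the quinone–prenyl C–C bond, made by Stille coupling of a bromoquinone with prenyltributylstannane under neutral conditions.
- Before that: the C–OMe bond, made by mono addition–elimination of methoxide on the symmetrical 2,5-dibromo-3,6-di(indolyl)quinone.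
- First: both quinone–indole C–C bonds, made by double base-mediated addition–elimination of indole on bromanil.
- No ring is formed in the route; the quinone ring and both indole rings are bought intact.

**Route**

Step 1
Reactants: 1 tetrabromo-1,4-benzoquinone (bromanil); 2 1H-indole (2.1 equiv)
Product: 4 dibromo-bis(indolyl)quinone [2,5-dibromo-3,6-di(1H-indol-3-yl)-1,4-benzoquinone], via mono-indolyl tribromoquinone 3 (not isolated)
Conditions: Cs2CO3 (2.5 equiv), MeCN, rt, dark, 16 h
Reagents that add atoms: none
Why: Base-mediated vinylogous addition–elimination (Michael addition/bromide loss) of indole C-3 on the bromoquinone occurs twice; the first indolyl group is a vinylogous-amide donor that deactivates the carbonyl it is conjugated with and so steers the second indole to the para carbon (2,5-dibromo-3,6-diindolyl pattern).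

Step 2
Reactants: 4 2,5-dibromo-3,6-di(1H-indol-3-yl)-1,4-benzoquinone
Product: 5 2-bromo-3,6-di(1H-indol-3-yl)-5-methoxy-1,4-benzoquinone
Conditions: NaOMe (1.1 equiv, added dropwise), MeOH/THF 1:1, 0 °C to rt; aq. NH4Cl
Reagents that add atoms: sodium methoxide, [Na+].[O-]C
Why: Addition–elimination (vinylogous acyl substitution) of methoxide at a C–Br carbon, where the new methoxy group forms a vinylogous ester that lowers the electrophilicity of the ring, so the second bromide reacts much more slowly and about one equivalent gives the mono-ether (the substrate is symmetrical, so there is no regiochemical issue).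

Step 3
Reactants: 5 2-bromo-3,6-di(1H-indol-3-yl)-5-methoxy-1,4-benzoquinone; 6 tributyl(3-methylbut-2-en-1-yl)stannane (1.5 equiv)
Product: 7 2,5-di(1H-indol-3-yl)-3-methoxy-6-(3-methylbut-2-en-1-yl)-1,4-benzoquinone (target CNP0506434.0)
Conditions: Pd(PPh3)4 (10 mol %), degassed 1,4-dioxane, 90 °C, argon, dark
Reagents that add atoms: none
Why: Stille cross-coupling, in which the bromoquinone C–Br (a vinylogous acyl bromide) adds oxidatively to zerovalent palladium, the prenyl group is transferred from tin, and reductive elimination from the prenylpalladium intermediate at its less hindered primary terminus gives the linear prenyl group; the neutral conditions avoid base-induced quinone-methide/chromene formation and leave the indole N–H and the methoxy group untouched.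

**Compound list**
1 | tetrabromo-1,4-benzoquinone (bromanil) | O=C1C(Br)=C(Br)C(=O)C(Br)=C1Br | starting material
2 | 1H-indole | c1ccc2[nH]ccc2c1 | starting material
3 | 2,3,5-tribromo-6-(1H-indol-3-yl)-1,4-benzoquinone | O=C1C(Br)=C(Br)C(=O)C(c2c[nH]c3ccccc23)=C1Br | intermediate
4 | 2,5-dibromo-3,6-di(1H-indol-3-yl)-1,4-benzoquinone | O=C1C(Br)=C(c2c[nH]c3ccccc23)C(=O)C(Br)=C1c1c[nH]c2ccccc12 | intermediate
5 | 2-bromo-3,6-di(1H-indol-3-yl)-5-methoxy-1,4-benzoquinone | COC1=C(c2c[nH]c3ccccc23)C(=O)C(Br)=C(c2c[nH]c3ccccc23)C1=O | intermediate
6 | tributyl(3-methylbut-2-en-1-yl)stannane | CCCC[Sn](CCCC)(CCCC)CC=C(C)C | starting material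
7 | 2,5-di(1H-indol-3-yl)-3-methoxy-6-(3-methylbut-2-en-1-yl)-1,4-benzoquinone | COC1=C(c2c[nH]c3ccccc23)C(=O)C(CC=C(C)C)=C(c2c[nH]c3ccccc23)C1=O | target

**Totals**
Total step count: 3. Longest linear sequence: 3 steps (1 → 4 → 5 → 7).

**Steps most likely to fail, with fallbacks**

Step 3 (Stille prenylation) is the riskiest: the stannane may couple partly through its tertiary end to give the 1,1-dimethylallyl isomer, and the quinone may interfere with the zerovalent palladium catalyst or the phosphine. The fallback sets out from 5 and separates C–C coupling from building the trisubstituted alkene. Stille coupling of 5 with allyltributylstannane (C=CC[Sn](CCCC)(CCCC)CCCC) under Pd(PPh3)4 in dioxane at 90 °C cannot give a transposed isomer and yields 2-allyl-3,6-di(1H-indol-3-yl)-5-methoxy-1,4-benzoquinone F6. Olefin cross-metathesis of F6 with excess 2-methyl-2-butene (CC=C(C)C) and second-generation Grubbs catalyst RuCl2(=CHPh)(PCy3)(H2IMes) in CH2Cl2 at 40 °C turns allyl into prenyl and comes back to the route at 7.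

Step 2 (mono-methoxylation) may give mixtures of 4, 5 and the dimethoxy compound, or may stall because methoxide deprotonates the indole N–H. The fallback sets out from 4 and relies on charge, not stoichiometry, for mono-selectivity. Aqueous NaOH (2.2 equiv) in THF at 0 °C to rt replaces one bromide by hydroxide; the hydroxyquinone is formed as its anion (a vinylogous carboxylate), which resists a second substitution. Acidification with HCl gives 2-bromo-5-hydroxy-3,6-di(1H-indol-3-yl)-1,4-benzoquinone F5. Chemoselective O-methylation of this vinylogous acid with trimethylsilyldiazomethane (C[Si](C)(C)C=[N+]=[N-]) in toluene/MeOH at 0 °C leaves the indole N–H untouched and comes back to the route at 5.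

Step 1 (double indolylation of bromanil) may suffer from N-arylation, over-substitution or the 2,6-isomer. The fallback sets out from 2 and swaps base-mediated substitution for acid-promoted conjugate addition followed by oxidation, on a core that has only two open positions. Indole 2 adds under conc. HCl (cat.) in THF at rt to an unsubstituted ring carbon of bought 2,5-dibromo-1,4-benzoquinone F1, giving 2,5-dibromo-3-(1H-indol-3-yl)benzene-1,4-diol F2. 2,3-Dichloro-5,6-dicyano-1,4-benzoquinone (DDQ) oxidises F2 in the same flask to 2,5-dibromo-3-(1H-indol-3-yl)-1,4-benzoquinone F3. A second acid-promoted addition of 2 at the only remaining C–H carbon gives 2,5-dibromo-3,6-di(1H-indol-3-yl)benzene-1,4-diol F4, and DDQ oxidation of F4 comes back to the route at 4.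

**Further compounds**
F1 | step 1 | 2,5-dibromo-1,4-benzoquinone (bought) | O=C1C=C(Br)C(=O)C=C1Br
F2 | step 1 | 2,5-dibromo-3-(1H-indol-3-yl)benzene-1,4-diol | Oc1cc(Br)c(O)c(-c2c[nH]c3ccccc23)c1Br
F3 | step 1 | 2,5-dibromo-3-(1H-indol-3-yl)-1,4-benzoquinone | O=C1C=C(Br)C(=O)C(c2c[nH]c3ccccc23)=C1Br
F4 | step 1 | 2,5-dibromo-3,6-di(1H-indol-3-yl)benzene-1,4-diol | Oc1c(Br)c(-c2c[nH]c3ccccc23)c(O)c(Br)c1-c1c[nH]c2ccccc12
F5 | step 2 | 2-bromo-5-hydroxy-3,6-di(1H-indol-3-yl)-1,4-benzoquinone | OC1=C(c2c[nH]c3ccccc23)C(=O)C(Br)=C(c2c[nH]c3ccccc23)C1=O
F6 | step 3 | 2-allyl-3,6-di(1H-indol-3-yl)-5-methoxy-1,4-benzoquinone | COC1=C(c2c[nH]c3ccccc23)C(=O)C(CC=C)=C(c2c[nH]c3ccccc23)C1=O
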